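## Structural features

The target is a pentasubstituted benzene. The ring is numbered C1 to C6 so that C1 carries the formyl carbon C7, C2 the chain C8H2–C9H(OAc)–undecyl, C3 a hydroxyl, C4 a methoxy group, C5 a hydrogen and C6 a hydroxyl. The C3 and C6 oxygens are para, so the core is a hydroquinone, methoxylated at C4 and formylated next to the C6 hydroxyl (a hydrogen-bonded salicylaldehyde). C9 is the only stereocentre (R); it is homobenzylic, has no stereogenic neighbour and carries the only acetate. The fragile groups are the electron-rich hydroquinone (air oxidation to the quinone), the aldehyde, and the secondary acetate, which must stay in place while two phenols are free. Without its acetyl group the C9 hydroxyl would close onto C7 as a lactol. The difficulty is regiochemical, not stereochemical: five different substituents must be placed around one ring, and the C9 oxygen must be distinguished from the two phenolic oxygens. The key step uses two features. Tying C7 to the C9 oxygen makes C7–C1=C2–C8–C9–O a dihydropyran that carries the C1=C2 alkene. C3–C4–C5–C6 with their oxygens correspond to a 3-methoxycyclobutene-1,2-dione, so that joining C1 to C6 completes the benzene ring.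

## Logic of the disconnections

19 is traced to 18 by putting acetyl groups back on the C3 and C6 oxygens. The phenols must be masked while C7 is brought to the aldehyde level, and aryl esters can be removed beside the alkyl ester at C9. The forward step must cleave two aryl O–acyl bonds and leave the C9 acetate and the aldehyde alone.

18 is traced to 16 by changing C7=O into C7–Br. A benzylic bromide para to the methoxy group is a reactive electrophile and is oxidised without a metal oxidant. The forward step needs an oxygen-transfer oxidation under weakly basic, non-nucleophilic conditions that three acetates survive.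

16 is traced to 15 by removing the C7–Br bond and the three O–acetyl bonds and reconnecting C7 to the C9 oxygen. This ties the aldehyde carbon and the carbinol oxygen into one cyclic benzylic ether, so no separate protecting groups are needed for C7 and C9–OH. The forward step must break the benzylic C7–O bond and not the C9–O bond, so that the acetyl group lands on the C9 oxygen with retention.

15 is traced to 12 by cutting the C1–C6 bond and folding C3–C6 back into a four-membered ring. One aromatic ring with four contiguous heteroatom and carbon substituents is replaced by a cyclobutenone joined through one C–C bond to a dihydropyran. The forward step needs outward rotation of the hydroxyl in the ring opening and a regiochemistry that is already written into the σ-framework of 12.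

12 is traced to 11 and 10 by cutting the bond between the carbinol carbon (future C3) and the alkenyl carbon (future C2). This separates the C4 building block from the C16 side-chain block. The forward addition must go to the carbonyl next to the methoxy-bearing carbon of 10.

10 is traced to 8 (through 9) by exchanging the ring hydrogen for a methoxy group. 8 is commercial and symmetrical, so a single hydride addition followed by acid-induced transposition removes one methoxy group without any selectivity problem.

11 is traced to 7 by lithium–bromine exchange. 7 is traced to 6 by cutting the ring C–C bond between the alkene CH and the OCH2 carbon, and the O–CH2 bond. This removes the heterocycle and leaves an open-chain homopropargylic alcohol plus a one-carbon electrophile. The cyclisation also fixes the halogen on the alkene carbon next to the ring CH2, which the regiochemistry of the key step requires. The forward step needs direct closure of the oxocarbenium ion; a competing [3,3] shift of that ion would pass through an achiral allenyl isomer and is the main threat to the stereocentre (see the closing section).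

6 is traced to 5 by cutting the propargylic C–C bond, 5 to 4 by opening the epoxide C–O bond, and 4 to 1 and 2 (through 3) by cutting the C–C bond that joins the decyl chain. All three forward reactions occur at CH2 carbons, so the configuration of 2 is carried unchanged into C9.

## Other disconnections considered

Alternative 1: The cut is the C1–C2 bond, with the whole arene unravelled into the triketo chain of 6-[(6R)-6-(tert-butyldimethylsilyloxy)-2,4-dioxoheptadecyl]-2,2-dimethyl-4H-1,3-dioxin-4-one A1. In the forward direction a mild base would make the dioxinone α-carbon attack the distal ketone; dehydration and enolisation would give the benzodioxinone A2.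
- In favour: the ring forms near room temperature, the regiochemistry is fixed by the chain, and A2 is air-stable. On mildness and on the stability of the key-step product this alternative is better than the chosen plan.
- Against: A2 is a resorcylate. C3 is still C–H and would need a late hydroxylation para to the C6 oxygen. The C4 hydroxyl must be methylated selectively. C7 sits at the carboxyl level inside the dioxinone and must be reduced. The silyl ether must be exchanged for the acetate. A1 itself needs several C-acylations.
- Comparison: 15 already carries all three ring oxygens in the right places and C7 at a level one oxidation from the aldehyde. This alternative is equal in regiochemical certainty and clearly worse in step economy.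

Alternative 2: The cuts are C2–C8, C1–C7 and C7–O. In the forward direction the iodide 1-iodo-4-methoxy-2,5-bis(methoxymethoxy)benzene A3, epoxide 5 and CO would be joined by a palladium/norbornene (Catellani) relay: C–H palladation at C2, alkylation by the epoxide CH2, norbornene loss, CO insertion and lactonisation to the isochromanone A4.
- In favour: it is convergent, it reuses 5, it leaves the C9 configuration untouched, and A4 is air-stable and reachable in about five steps. On convergence and on robustness of intermediates it is equal or better.
- Against: the C–H bond to be palladated lies between the palladium-bearing carbon and an OMOM group, a crowded site for this relay, and CO can intercept the aryl palladium species before the alkylation. The lactone also holds C7 one oxidation level too high. Partial reduction would give the lactol (3R)-6-methoxy-5,8-bis(methoxymethoxy)-3-undecyl-3,4-dihydro-1H-isochromen-1-ol A5, in which the aldehyde and the C9 hydroxyl mask each other. Freeing the aldehyde while acetylating C9–O would then need a ring-opening, trapping and release sequence plus acidic MOM removal.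
- Comparison: the benzylic ether of 15 is opened and acetylated on the C9 oxygen in one operation. The key step of this alternative is mechanistically less secure and its endgame is longer, so the total is no shorter.

Alternative 3: The cuts are C2–C3 and C1–C6. In the forward direction the siloxyfuran tert-butyl[(4-methoxyfuran-2-yl)oxy]dimethylsilane A6 would add across the triple bond of the ynal (5R)-1-oxohexadec-2-yn-5-yl acetate A7 (two steps from 6), and the oxanorbornadiene would open to the arene A8.
- In favour: A8 differs from the target only by one silyl group. The aldehyde, the C9 acetate and all ring oxygens are in place, and the sequence would take about eight steps with seven in the longest line, against ten and nine for the chosen plan. On step economy and on the simplicity of the endgame this alternative is better.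
- Against: the regiochemistry rests on orbital polarisation and not on connectivity. The doubly activated furan can add as a vinylogous silyl enolate without closing the ring. Lewis-acid assistance risks desilylation to the butenolide. The ynal is prone to conjugate addition and to loss of the β-acetoxy group.
- Comparison: in the chosen plan the substitution pattern is fixed by a σ-bond made in a separate addition step, and the thermal step has close precedent for alkenyl cyclobutenones. It gives up two or three steps for that predictability.

Key step: step 7

Assumption: 12 is carried forward as the mixture of its two C4 epimers, because this centre becomes sp2 in step 7; the locants C1 to C9 used below are those defined under Structural features.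

## Route

Step 1
Reactants: 1 1-bromodecane; 2 (R)-epichlorohydrin
Product: 4 (2R)-1-chlorotridecan-2-ol, via decylmagnesium bromide 3 (not isolated)
Conditions: Mg, THF, rt to 40 °C; then CuI (5 mol%), 2, THF, −40 to −20 °C; aq. NH4Cl
Reagents that add atoms: none
Why: Copper-catalysed Grignard opening of a terminal epoxide by SN2 attack at the unsubstituted epoxide carbon. The stereocentre of 2 does not react, so its configuration passes into 4 unchanged (R, the CH2Cl group keeping its CIP rank).

Step 2
Reactants: 4 (2R)-1-chlorotridecan-2-ol
Product: 5 (2R)-2-undecyloxirane
Conditions: NaOH (aq. 2 M), Et2O, rt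
Reagents that add atoms: none
Why: Intramolecular Williamson closure. The alkoxide displaces chloride at the primary carbon, so the C–O bond at the stereocentre is kept and 5 is (R).

Step 3
Reactants: 5 (2R)-2-undecyloxirane
Product: 6 (4R)-pentadec-1-yn-4-ol
Conditions: LiC≡CH·H2NCH2CH2NH2, DMSO/THF, 0 °C to rt; aq. NH4Cl
Reagents that add atoms: lithium acetylide ethylenediamine complex, [Li+].[C-]#C.NCCN
Why: Acetylide opening of a terminal epoxide in a dipolar aprotic medium, with attack only at the CH2 terminus. The carbinol centre is untouched and becomes C9 of the target with R configuration.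

Step 4
Reactants: 6 (4R)-pentadec-1-yn-4-ol
Product: 7 (2R)-4-bromo-2-undecyl-3,6-dihydro-2H-pyran
Conditions: (CH2O)n, FeBr3 (1.0 equiv), CH2Br2, 0 °C to rt
Reagents that add atoms: paraformaldehyde (as formaldehyde), C=O; iron tribromide, Br[Fe](Br)Br
Why: Alkyne Prins cyclisation promoted by FeBr3. The oxocarbenium ion from 6 and formaldehyde is attacked by the terminal alkyne carbon (6-endo closure, new C–C bond to the formaldehyde carbon), and bromide captures the ring vinyl cation, which places Br on the alkene carbon next to the ring CH2 that adjoins the stereocentre. On this direct path no bond to the stereocentre is broken.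

Step 5
Reactants: 8 dimethyl squarate
Product: 10 3-methoxycyclobut-3-ene-1,2-dione, via 4-hydroxy-2,3-dimethoxycyclobut-2-en-1-one 9 (not isolated)
Conditions: LiAlH(OtBu)3, THF, −78 °C; then conc. aq. HCl, CH2Cl2, 0 °C to rt
Reagents that add atoms: water, O
Why: 1,2-Hydride delivery to one vinylogous ester carbonyl of 8 by a bulky alkoxyaluminium hydride, then acid-induced allylic transposition (ionisation of the carbinol, water addition at the methoxy-stabilised cation, loss of methanol), the established squarate-to-semisquarate conversion. No stereocentre remains.

Step 6
Reactants: 7 (2R)-4-bromo-2-undecyl-3,6-dihydro-2H-pyran; 10 3-methoxycyclobut-3-ene-1,2-dione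
Product: 12 4-hydroxy-3-methoxy-4-[(2R)-2-undecyl-3,6-dihydro-2H-pyran-4-yl]cyclobut-2-en-1-one (both C4 epimers), via [(2R)-2-undecyl-3,6-dihydro-2H-pyran-4-yl]lithium 11 (not isolated)
Conditions: t-BuLi (2.0 equiv), THF, −78 °C; then 10, THF, −78 °C; aq. NH4Cl
Reagents that add atoms: none
Why: Bromine–lithium exchange (the second equivalent of t-BuLi consumes t-BuBr) followed by 1,2-addition of the alkenyllithium to a cyclobutenedione, the standard entry to 4-alkenyl-4-hydroxycyclobutenones. Addition goes to the carbonyl flanked by the methoxy-bearing carbon, because the other carbonyl is deactivated as a vinylogous ester. The new carbinol centre forms unselectively, which does not matter.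

Step 7
Reactants: 12 4-hydroxy-3-methoxy-4-[(2R)-2-undecyl-3,6-dihydro-2H-pyran-4-yl]cyclobut-2-en-1-one (both C4 epimers)
Product: 15 (3R)-6-methoxy-3-undecylisochromane-5,8-diol, via dienylketene 13 (not isolated), via dienone 14 (not isolated)
Conditions: p-xylene (degassed), 138 °C, Ar
Reagents that add atoms: none
Why: Thermal conrotatory 4π opening of the cyclobutenone breaks the C(OH)–C(=O) bond and gives the (Z)-dienylketene 13; the donor hydroxyl rotates outward, so the dihydropyranyl group points toward the ketene. Disrotatory 6π electrocyclisation of the ketene C=C, the enol ether C=C and the ring alkene then joins the ketene carbon (C6) to the dihydropyran CH (C1) and gives dienone 14. This is the only ring closed, a six-membered carbocycle formed by electrocyclisation and fused to the existing pyran, and enolisation of 14 makes it the benzene ring of 15. The closest known reaction is the Moore rearrangement of 4-alkenyl-4-hydroxycyclobutenones to hydroquinones. No stereocentre is created: the carbinol centre of 12 becomes sp2, the sp3 ring-fusion carbon of 14 is lost on aromatisation, and the undecyl-bearing centre (C9) lies outside the reacting array and stays R. The step needs torquoselectivity and regiochemistry. The hydroxyl donor supplies the first. The second is fixed by connectivity: the methoxy carbon is bonded to the carbinol carbon, so OMe ends next to the C3 hydroxyl, and the ring alkene has its CH on the OCH2 side, so C7 ends on C1 and C8 on C2. The free hydroquinone is expected because the carbinol is unprotected, so air is excluded throughout.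

Step 8
Reactants: 15 (3R)-6-methoxy-3-undecylisochromane-5,8-diol
Product: 16 (2R)-1-[3,6-bis(acetyloxy)-2-(bromomethyl)-5-methoxyphenyl]tridecan-2-yl acetate
Conditions: AcBr (4 equiv), ZnBr2 (0.1 equiv), CH2Cl2, 0 °C to rt, Ar
Reagents that add atoms: acetyl bromide, CC(=O)Br
Why: Zinc-halide-assisted acylative ether cleavage. After fast O-acetylation of both phenols, acetyl transfer to the ring oxygen gives an acyloxonium ion that bromide opens at the primary benzylic carbon C7 (activated by the para methoxy group) and not at the secondary C9. The C9–O bond is never broken, so the acetate is placed on C9 with retention (R).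

Step 9
Reactants: 16 (2R)-1-[3,6-bis(acetyloxy)-2-(bromomethyl)-5-methoxyphenyl]tridecan-2-yl acetate
Product: 18 (2R)-1-[3,6-bis(acetyloxy)-2-formyl-5-methoxyphenyl]tridecan-2-yl acetate, via alkoxysulfonium bromide 17 (not isolated)
Conditions: DMSO (dry), NaHCO3, rt to 50 °C
Reagents that add atoms: dimethyl sulfoxide, CS(C)=O
Why: Kornblum oxidation. The DMSO oxygen displaces the activated benzylic bromide to give alkoxysulfonium salt 17, which bicarbonate converts through its ylide into the aldehyde and dimethyl sulfide. The weak, non-nucleophilic base and the dry medium leave the three acetates in place.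

Step 10
Reactants: 18 (2R)-1-[3,6-bis(acetyloxy)-2-formyl-5-methoxyphenyl]tridecan-2-yl acetate
Product: 19 (2R)-1-(2-formyl-3,6-dihydroxy-5-methoxyphenyl)tridecan-2-yl acetate
Conditions: NaHCO3, MeOH (degassed), rt, Ar; pH 5 buffer work-up
Reagents that add atoms: none
Why: Base-catalysed methanolysis distinguishes the esters by leaving-group ability: the two aryl acetates (one further activated by the ortho formyl group) are cleaved much faster than the secondary alkyl acetate. Any acetyl transfer between the C3 phenoxide and the C9 oxygen favours the alkyl acetate, which is the arrangement of the target.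

## Compound list

1 | 1-bromodecane | CCCCCCCCCCBr | starting material
2 | (R)-epichlorohydrin, (2R)-2-(chloromethyl)oxirane | ClC[C@H]1CO1 | starting material
3 | decylmagnesium bromide | CCCCCCCCCC[Mg]Br | intermediate
4 | (2R)-1-chlorotridecan-2-ol | ClC[C@H](O)CCCCCCCCCCC | intermediate
5 | (2R)-2-undecyloxirane | CCCCCCCCCCC[C@@H]1CO1 | intermediate
6 | (4R)-pentadec-1-yn-4-ol | CCCCCCCCCCC[C@@H](O)CC#C | intermediate
7 | (2R)-4-bromo-2-undecyl-3,6-dihydro-2H-pyran | CCCCCCCCCCC[C@@H]1CC(Br)=CCO1 | intermediate
8 | dimethyl squarate, 3,4-dimethoxycyclobut-3-ene-1,2-dione | COC1=C(OC)C(=O)C1=O | starting material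
9 | 4-hydroxy-2,3-dimethoxycyclobut-2-en-1-one | COC1=C(OC)C(=O)C1O | intermediate
10 | 3-methoxycyclobut-3-ene-1,2-dione | COC1=CC(=O)C1=O | intermediate
11 | [(2R)-2-undecyl-3,6-dihydro-2H-pyran-4-yl]lithium | CCCCCCCCCCC[C@@H]1CC([Li])=CCO1 | intermediate
12 | 4-hydroxy-3-methoxy-4-[(2R)-2-undecyl-3,6-dihydro-2H-pyran-4-yl]cyclobut-2-en-1-one (both C4 epimers) | CCCCCCCCCCC[C@@H]1CC(=CCO1)C2(O)C(=O)C=C2OC | intermediate
13 | (3Z)-4-hydroxy-3-methoxy-4-[(2R)-2-undecyl-3,6-dihydro-2H-pyran-4-yl]buta-1,3-dien-1-one (dienylketene) | CCCCCCCCCCC[C@@H]1CC(=CCO1)/C(O)=C(OC)\C=C=O | intermediate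
14 | (3R)-5-hydroxy-6-methoxy-3-undecyl-3,4-dihydro-1H-isochromen-8(8aH)-one (dienone, C8a unspecified) | CCCCCCCCCCC[C@@H]1CC2=C(O)C(OC)=CC(=O)C2CO1 | intermediate
15 | (3R)-6-methoxy-3-undecylisochromane-5,8-diol | CCCCCCCCCCC[C@@H]1Cc2c(O)c(OC)cc(O)c2CO1 | intermediate
16 | (2R)-1-[3,6-bis(acetyloxy)-2-(bromomethyl)-5-methoxyphenyl]tridecan-2-yl acetate | CCCCCCCCCCC[C@H](Cc1c(OC(C)=O)c(OC)cc(OC(C)=O)c1CBr)OC(C)=O | intermediate
17 | ({3,6-bis(acetyloxy)-2-[(2R)-2-(acetyloxy)tridecyl]-4-methoxyphenyl}methoxy)dimethylsulfonium bromide | CCCCCCCCCCC[C@H](Cc1c(OC(C)=O)c(OC)cc(OC(C)=O)c1CO[S+](C)C)OC(C)=O.[Br-] | intermediate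
18 | (2R)-1-[3,6-bis(acetyloxy)-2-formyl-5-methoxyphenyl]tridecan-2-yl acetate | CCCCCCCCCCC[C@H](Cc1c(OC(C)=O)c(OC)cc(OC(C)=O)c1C=O)OC(C)=O | intermediate
19 | (2R)-1-(2-formyl-3,6-dihydroxy-5-methoxyphenyl)tridecan-2-yl acetate | CCCCCCCCCCC[C@H](Cc1c(O)c(OC)cc(O)c1C=O)OC(C)=O | target

## Step count and least certain steps

Total step count: 10. Longest linear sequence: 9 steps (steps 1 to 4 and 6 to 10); step 5 is a one-step side branch.

Step 7 (key step). The most likely failure is oxidative loss of the product during isolation: the methoxy-substituted hydroquinone is electron-rich and air converts it to the quinone. A smaller risk is inward rotation of the hydroxyl, which would let the ketene be trapped as a lactone instead of closing the ring. The fallback sets out from 12. After the same thermolysis the crude mixture is oxidised on purpose (Ag2O, Et2O) to the air-stable quinone (3R)-6-methoxy-3-undecyl-3,4-dihydro-1H-isochromene-5,8-dione F1, which can be purified and stored. Just before step 8 it is reduced with aqueous Na2S2O4 in a two-phase system, and the route is rejoined at 15, used without purification.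

Step 4. The most likely failure is erosion of configuration and loss of material through a 2-oxonia [3,3] shift. The formaldehyde-derived oxocarbenium ion can isomerise to a more substituted, achiral allenylmethyl oxocarbenium ion, which either returns with either configuration or is hydrolysed and lets the side chains exchange. The fallback avoids the cationic closure. It sets out from 6 and proceeds as follows:
- Double deprotonation (n-BuLi, 2 equiv) and formylation with DMF, quenched into aqueous KH2PO4, would give (5R)-5-hydroxyhexadec-2-ynal F2.
- Conjugate addition of pyrrolidine would give the enaminal (5R)-5-hydroxy-3-(pyrrolidin-1-yl)hexadec-2-enal F3, and aqueous acid would close it to (2R)-2-undecyl-2,3-dihydro-4H-pyran-4-one F4.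
- Conjugate reduction with LiBH(s-Bu)3 and trapping of the enolate with N-(5-chloro-2-pyridyl)triflimide would give (2R)-2-undecyl-3,6-dihydro-2H-pyran-4-yl trifluoromethanesulfonate F5, whose alkene position is dictated by the enone.
- Me3SnSnMe3, Pd(PPh3)4 and LiCl would give trimethyl[(2R)-2-undecyl-3,6-dihydro-2H-pyran-4-yl]stannane F6.
- Tin–lithium exchange with MeLi would deliver 11, where the route is rejoined for the addition to 10.

Step 6. The most likely failure is loss of regiocontrol or of material in the addition: proton abstraction from the acidic ring C–H of 10, or attack at the vinylogous ester carbonyl, which would end with the methoxy group next to C6 instead of C3. The fallback builds the regiochemistry into the electrophile. It sets out from 8 and proceeds as follows: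
- Monoketalisation (MeOSiMe3, Me3SiOTf cat.) would give 2,3,4,4-tetramethoxycyclobut-2-en-1-one F7.
- 1,2-Reduction with i-Bu2AlH at −78 °C would give 2,3,4,4-tetramethoxycyclobut-2-en-1-ol F8.
- Mild acid would transpose F8 with loss of methanol to 2,4,4-trimethoxycyclobut-2-en-1-one F9, whose only carbonyl is the one flanked by the methoxy-bearing carbon.
- Addition of 11 would give 2,4,4-trimethoxy-1-[(2R)-2-undecyl-3,6-dihydro-2H-pyran-4-yl]cyclobut-2-en-1-ol F10.
- Brief aqueous acid would unmask the ketal, and the route is rejoined at 12.

Step 8. The most likely failure is Lewis-acid ionisation of the para-methoxy-activated benzylic bromide followed by Friedel–Crafts self-alkylation at the free C5 position. Ring acylation or HBr-promoted side reactions could also occur before both phenols are acetylated. The fallback separates protection from cleavage and avoids the Lewis acid. It sets out from 15 and proceeds as follows: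
- Ac2O and pyridine would give (3R)-6-methoxy-3-undecylisochromane-5,8-diyl diacetate F11.
- Acetyl iodide generated from AcCl and NaI in MeCN would open the ether to (2R)-1-[3,6-bis(acetyloxy)-2-(iodomethyl)-5-methoxyphenyl]tridecan-2-yl acetate F12.
- Without isolation, F12 would be taken up in dry DMSO with NaHCO3 and oxidised through ({3,6-bis(acetyloxy)-2-[(2R)-2-(acetyloxy)tridecyl]-4-methoxyphenyl}methoxy)dimethylsulfonium iodide F13, and the route is rejoined at 18.

## Further compounds

F1 | step 7 | (3R)-6-methoxy-3-undecyl-3,4-dihydro-1H-isochromene-5,8-dione | CCCCCCCCCCC[C@@H]1CC2=C(CO1)C(=O)C=C(OC)C2=O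
F2 | step 4 | (5R)-5-hydroxyhexadec-2-ynal | CCCCCCCCCCC[C@@H](O)CC#CC=O
F3 | step 4 | (5R)-5-hydroxy-3-(pyrrolidin-1-yl)hexadec-2-enal | CCCCCCCCCCC[C@@H](O)CC(N1CCCC1)=CC=O
F4 | step 4 | (2R)-2-undecyl-2,3-dihydro-4H-pyran-4-one | CCCCCCCCCCC[C@@H]1CC(=O)C=CO1
F5 | step 4 | (2R)-2-undecyl-3,6-dihydro-2H-pyran-4-yl trifluoromethanesulfonate | CCCCCCCCCCC[C@@H]1CC(OS(=O)(=O)C(F)(F)F)=CCO1
F6 | step 4 | trimethyl[(2R)-2-undecyl-3,6-dihydro-2H-pyran-4-yl]stannane | CCCCCCCCCCC[C@@H]1CC([Sn](C)(C)C)=CCO1
F7 | step 6 | 2,3,4,4-tetramethoxycyclobut-2-en-1-one | COC1=C(OC)C(OC)(OC)C1=O
F8 | step 6 | 2,3,4,4-tetramethoxycyclobut-2-en-1-ol | COC1=C(OC)C(OC)(OC)C1O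
F9 | step 6 | 2,4,4-trimethoxycyclobut-2-en-1-one | COC1=CC(OC)(OC)C1=O
F10 | step 6 | 2,4,4-trimethoxy-1-[(2R)-2-undecyl-3,6-dihydro-2H-pyran-4-yl]cyclobut-2-en-1-ol | CCCCCCCCCCC[C@@H]1CC(=CCO1)C2(O)C(OC)=CC2(OC)OC
F11 | step 8 | (3R)-6-methoxy-3-undecylisochromane-5,8-diyl diacetate | CCCCCCCCCCC[C@@H]1Cc2c(OC(C)=O)c(OC)cc(OC(C)=O)c2CO1
F12 | step 8 | (2R)-1-[3,6-bis(acetyloxy)-2-(iodomethyl)-5-methoxyphenyl]tridecan-2-yl acetate | CCCCCCCCCCC[C@H](Cc1c(OC(C)=O)c(OC)cc(OC(C)=O)c1CI)OC(C)=O
F13 | step 8 | ({3,6-bis(acetyloxy)-2-[(2R)-2-(acetyloxy)tridecyl]-4-methoxyphenyl}methoxy)dimethylsulfonium iodide | CCCCCCCCCCC[C@H](Cc1c(OC(C)=O)c(OC)cc(OC(C)=O)c1CO[S+](C)C)OC(C)=O.[I-]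
A1 | alternative 1 | 6-[(6R)-6-(tert-butyldimethylsilyloxy)-2,4-dioxoheptadecyl]-2,2-dimethyl-4H-1,3-dioxin-4-one | CCCCCCCCCCC[C@H](CC(=O)CC(=O)CC1=CC(=O)OC(C)(C)O1)O[Si](C)(C)C(C)(C)C
A2 | alternative 1 | 5-[(2R)-2-(tert-butyldimethylsilyloxy)tridecyl]-7-hydroxy-2,2-dimethyl-4H-1,3-benzodioxin-4-one | CCCCCCCCCCC[C@H](Cc1cc(O)cc2OC(C)(C)OC(=O)c12)O[Si](C)(C)C(C)(C)C
A3 | alternative 2 | 1-iodo-4-methoxy-2,5-bis(methoxymethoxy)benzene | COCOc1cc(OC)c(OCOC)cc1I
A4 | alternative 2 | (3R)-6-methoxy-5,8-bis(methoxymethoxy)-3-undecylisochroman-1-one | CCCCCCCCCCC[C@@H]1Cc2c(OCOC)c(OC)cc(OCOC)c2C(=O)O1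
A5 | alternative 2 | (3R)-6-methoxy-5,8-bis(methoxymethoxy)-3-undecyl-3,4-dihydro-1H-isochromen-1-ol | CCCCCCCCCCC[C@@H]1Cc2c(OCOC)c(OC)cc(OCOC)c2C(O)O1
A6 | alternative 3 | tert-butyl[(4-methoxyfuran-2-yl)oxy]dimethylsilane | COc1coc(O[Si](C)(C)C(C)(C)C)c1
A7 | alternative 3 | (5R)-1-oxohexadec-2-yn-5-yl acetate | CCCCCCCCCCC[C@H](CC#CC=O)OC(C)=O
A8 | alternative 3 | (2R)-1-[3-(tert-butyldimethylsilyloxy)-2-formyl-6-hydroxy-5-methoxyphenyl]tridecan-2-yl acetate | CCCCCCCCCCC[C@H](Cc1c(O)c(OC)cc(O[Si](C)(C)C(C)(C)C)c1C=O)OC(C)=O
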